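The route disconnects the C3–C1' and C4–Br bonds of the furanone ring (O1, C2 to C5) together. C3 is the α-carbon of the C2 carbonyl, it carries the carbinol C1', and its neighbour C4 carries bromine: the pattern left by conjugate addition of bromide to a C3≡C4 ynoate followed by aldol capture at C3. One operation therefore joins butanal, bromide and the ynoate, sets C1' as (R) under a chiral boron Lewis acid and fixes the C3=C4 geometry; no ring closes. The precursor is tert-butyl 4-methylpent-4-en-2-ynoate: its isopropenyl group is a masked C5 ketone with C6 as methyl, and the tert-butyl ester lets the lactone close later under anhydrous acid.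

Key step: step 2

Remarks on the chemistry
- Atom labels: furanone ring O1, C2 (carbonyl), C3, C4 (Br), C5; exocyclic C6; side chain C1' (carbinol) to C4'. The same labels are used for the open-chain compounds.
- Target check: CIP analysis of the target SMILES gives (R) at C1' and (Z) at C5=C6 (iodine on the side of O1).
- Assumption: by the usual binding model for aldehydes on this boron Lewis acid, the catalyst from (S)-α,α-diphenylprolinol should direct attack to the Si face of butanal, which is (R) at C1'. If the first run shows the other sense, the catalyst from the (R)-amino alcohol is used with no other change.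
- Catalyst (not numbered): N-protonated B-(o-tolyl)oxazaborolidine of (S)-α,α-diphenylprolinol as its bis(trifluoromethanesulfonyl)imide salt, SMILES Cc1ccccc1B1OC(c2ccccc2)(c2ccccc2)[C@@H]2CCC[NH+]12.FC(F)(F)S(=O)(=O)[N-]S(=O)(=O)C(F)(F)F.
- Design point: an ethyl ester at C2 would need aqueous or forcing acid to close the lactone next to the C1' acetate. A tert-butyl ester is carried instead, and ring closure is split into acidolysis with lactol formation (step 5) and dehydration (step 6).

Step 1
Reactants: 1 2-methylbut-1-en-3-yne; 2 di-tert-butyl dicarbonate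
Product: 4 tert-butyl 4-methylpent-4-en-2-ynoate, via (3-methylbut-3-en-1-yn-1-yl)lithium 3 (not isolated)
Conditions: n-BuLi, THF, −78 °C; then Boc2O, −78 → 0 °C; aq. NH4Cl
Reagents that add atoms: di-tert-butyl dicarbonate 2, CC(C)(C)OC(=O)OC(=O)OC(C)(C)C
Why: Deprotonation of the terminal alkyne and C-acylation of the lithium acetylide by Boc2O (acetylide alkoxycarbonylation) is a standard entry to tert-butyl alkynoates, and the isopropenyl group is inert to these conditions.

Step 2
Reactants: 4 tert-butyl 4-methylpent-4-en-2-ynoate; 5 butanal; 6 bromotrimethylsilane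
Product: 9 tert-butyl (2E)-3-bromo-2-[(1R)-1-hydroxybutyl]-4-methylpenta-2,4-dienoate, via silyl bromoallenolate 7 (not isolated), via aldol trimethylsilyl ether 8 (not isolated)
Conditions: (S)-oxazaborolidinium bis(trifluoromethanesulfonyl)imide (20 mol%; made from (S)-α,α-diphenylprolinol and o-tolylboronic acid, then HN(SO2CF3)2), Me3SiBr, CH2Cl2, −78 °C; then 1 M HCl, THF, 0 °C
Reagents that add atoms: butanal 5, CCCC=O; bromotrimethylsilane 6, C[Si](C)(C)Br
Why: Proposed new method: Me3SiBr delivers bromide to C4 of ynoate 4 in a reversible 1,4-addition that gives the O-silyl bromoallenolate 7, whose C3 adds to butanal held on the boron atom of the chiral oxazaborolidinium ion; silyl transfer to the aldolate oxygen frees the catalyst and leaves silyl ether 8, which dilute acid cleaves to 9. The closest known reaction is the catalytic enantioselective three-component coupling of terminal propiolates, aldehydes and Me3SiI to β-iodo Morita–Baylis–Hillman esters, extended here to bromide and to an internal 4-alkenyl ynoate. No ring closes in this step. C1' is controlled by the catalyst: the aldehyde is bound to boron with a formyl C–H···O contact and one of its faces is covered by a phenyl group of the catalyst, so C3 should reach the Si face and give (R). The C3=C4 geometry is controlled by the substrate: the electrophile must approach C3 in the plane of the two C4 substituents and should come from the side of bromine, not from that of the bulkier isopropenyl group, which puts C1' cis to Br and the ester cis to C5, and −78 °C should keep this kinetic isomer from equilibrating. The step also needs 1,4- over 1,6-addition of bromide, which is favoured because C4 is the β-carbon of the ynoate and its attack gives an ester-stabilised allenolate, whereas attack at the alkene terminus would give a higher cumulenolate; the isopropenyl group is otherwise inert to Me3SiBr at this temperature.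

Step 3
Reactants: 9 tert-butyl (2E)-3-bromo-2-[(1R)-1-hydroxybutyl]-4-methylpenta-2,4-dienoate; 10 acetic anhydride
Product: 11 tert-butyl (2E)-2-[(1R)-1-acetoxybutyl]-3-bromo-4-methylpenta-2,4-dienoate
Conditions: Ac2O, pyridine, DMAP (cat.), CH2Cl2, 0 °C → rt
Reagents that add atoms: acetic anhydride 10, CC(=O)OC(C)=O
Why: DMAP-catalysed O-acylation of a secondary allylic alcohol; C3 and C4 are fully substituted, so allylic transposition is not expected and C1' is not touched.

Step 4
Reactants: 11 tert-butyl (2E)-2-[(1R)-1-acetoxybutyl]-3-bromo-4-methylpenta-2,4-dienoate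
Product: 13 tert-butyl (2E)-2-[(1R)-1-acetoxybutyl]-3-bromo-4-oxopent-2-enoate, via secondary ozonide 12 (not isolated)
Conditions: O3, CH2Cl2, −78 °C, Sudan Red 7B as end-point dye; then Me2S, −78 °C → rt
Reagents that add atoms: ozone, [O-][O+]=O
Why: Ozonolysis with reductive work-up; electrophilic ozone should select the 1,1-disubstituted isopropenyl alkene over the tetrasubstituted C3=C4 bond, which is deactivated by the ester and by bromine, and the dye guards against over-oxidation.

Step 5
Reactants: 13 tert-butyl (2E)-2-[(1R)-1-acetoxybutyl]-3-bromo-4-oxopent-2-enoate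
Product: 15 (1R)-1-(4-bromo-5-hydroxy-5-methyl-2-oxo-2,5-dihydrofuran-3-yl)butyl acetate (both C5 epimers), via keto acid 14 (not isolated)
Conditions: TFA, CH2Cl2, 0 °C → rt
Reagents that add atoms: none
Why: Acidolysis of the tert-butyl ester (loss of isobutene) frees the acid, which should add at once to the cis C5 ketone to form the five-membered lactol (ring–chain tautomerism of cis-β-acylacrylic acids); the acetate and C1' are stable to anhydrous TFA.

Step 6
Reactants: 15 (1R)-1-(4-bromo-5-hydroxy-5-methyl-2-oxo-2,5-dihydrofuran-3-yl)butyl acetate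
Product: 16 (1R)-1-(4-bromo-5-methylidene-2-oxo-2,5-dihydrofuran-3-yl)butyl acetate
Conditions: P2O5, CH2Cl2, reflux
Reagents that add atoms: none
Why: Acid-mediated dehydration of a γ-hydroxy-γ-methylbutenolide through the acyloxy-stabilised C5 cation is the established way to 5-methylene-2(5H)-furanones; C4 has no hydrogen, so only the C6 methyl group can lose a proton.

Step 7
Reactants: 16 (1R)-1-(4-bromo-5-methylidene-2-oxo-2,5-dihydrofuran-3-yl)butyl acetate; 17 iodine monochloride
Product: 19 (1R)-1-[(5Z)-4-bromo-5-(iodomethylidene)-2-oxo-2,5-dihydrofuran-3-yl]butyl acetate (target), via chloro iodide adduct 18 (not isolated)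
Conditions: ICl, CH2Cl2, −78 → 0 °C; then i-Pr2NEt, 0 °C
Reagents that add atoms: iodine monochloride 17, ClI
Why: Electrophilic addition–elimination at the only electron-rich alkene: iodine adds to C6, chloride caps the C5 oxocarbenium ion, and base-induced loss of HCl (the only β-hydrogens are on C6) should restore C5=C6 with iodine turned away from the C4 bromine, i.e. (Z), in analogy to the bromination–dehydrobromination route to (Z)-bromomethylene furanones.

Compound list
1 | 2-methylbut-1-en-3-yne | C=C(C)C#C | starting material
2 | di-tert-butyl dicarbonate | CC(C)(C)OC(=O)OC(=O)OC(C)(C)C | starting material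
3 | (3-methylbut-3-en-1-yn-1-yl)lithium (not isolated) | [Li]C#CC(C)=C | intermediate
4 | tert-butyl 4-methylpent-4-en-2-ynoate | C=C(C)C#CC(=O)OC(C)(C)C | intermediate
5 | butanal | CCCC=O | starting material
6 | bromotrimethylsilane | C[Si](C)(C)Br | starting material
7 | [(3-bromo-1-tert-butoxy-4-methylpenta-1,2,4-trien-1-yl)oxy]trimethylsilane, the silyl bromoallenolate (racemic axis, not isolated) | C=C(C)C(Br)=C=C(OC(C)(C)C)O[Si](C)(C)C | intermediate
8 | tert-butyl (2E)-3-bromo-4-methyl-2-[(1R)-1-(trimethylsilyloxy)butyl]penta-2,4-dienoate (not isolated) | CCC[C@@H](O[Si](C)(C)C)/C(C(=O)OC(C)(C)C)=C(\Br)C(C)=C | intermediate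
9 | tert-butyl (2E)-3-bromo-2-[(1R)-1-hydroxybutyl]-4-methylpenta-2,4-dienoate | CCC[C@@H](O)/C(C(=O)OC(C)(C)C)=C(\Br)C(C)=C | intermediate
10 | acetic anhydride | CC(=O)OC(C)=O | starting material
11 | tert-butyl (2E)-2-[(1R)-1-acetoxybutyl]-3-bromo-4-methylpenta-2,4-dienoate | CCC[C@@H](OC(C)=O)/C(C(=O)OC(C)(C)C)=C(\Br)C(C)=C | intermediate
12 | tert-butyl (2E)-2-[(1R)-1-acetoxybutyl]-3-bromo-3-(3-methyl-1,2,4-trioxolan-3-yl)prop-2-enoate, the secondary ozonide (ring carbon epimers, not isolated) | CCC[C@@H](OC(C)=O)/C(C(=O)OC(C)(C)C)=C(\Br)C1(C)OCOO1 | intermediate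
13 | tert-butyl (2E)-2-[(1R)-1-acetoxybutyl]-3-bromo-4-oxopent-2-enoate | CCC[C@@H](OC(C)=O)/C(C(=O)OC(C)(C)C)=C(\Br)C(C)=O | intermediate
14 | (2E)-2-[(1R)-1-acetoxybutyl]-3-bromo-4-oxopent-2-enoic acid (not isolated) | CCC[C@@H](OC(C)=O)/C(C(=O)O)=C(\Br)C(C)=O | intermediate
15 | (1R)-1-(4-bromo-5-hydroxy-5-methyl-2-oxo-2,5-dihydrofuran-3-yl)butyl acetate (both C5 epimers) | CCC[C@@H](OC(C)=O)C1=C(Br)C(C)(O)OC1=O | intermediate
16 | (1R)-1-(4-bromo-5-methylidene-2-oxo-2,5-dihydrofuran-3-yl)butyl acetate | CCC[C@@H](OC(C)=O)C1=C(Br)C(=C)OC1=O | intermediate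
17 | iodine monochloride | ClI | starting material
18 | (1R)-1-[4-bromo-5-chloro-5-(iodomethyl)-2-oxo-2,5-dihydrofuran-3-yl]butyl acetate (both C5 epimers, not isolated) | CCC[C@@H](OC(C)=O)C1=C(Br)C(Cl)(CI)OC1=O | intermediate
19 | (1R)-1-[(5Z)-4-bromo-5-(iodomethylidene)-2-oxo-2,5-dihydrofuran-3-yl]butyl acetate | CCC[C@@H](OC(C)=O)C1=C(Br)/C(=C/I)OC1=O | target

Total step count: 7
Longest linear sequence: 7 steps (from 1 to 19)

Steps most likely to fail

Step 2 (bears the label). Bromide may fail to add to the internal ynoate or may add 1,6; the aldehyde may approach C3 from the isopropenyl side and give the wrong C3=C4 geometry; facial control at butanal may be weak. The fallback sets out from butanal 5 and comes back to the route at keto ester 13, using only established reaction types. Butanal 5, commercial tert-butyl propiolate and Me3SiI would be coupled under the same boron catalyst at −78 °C, the form in which this three-component reaction is established (terminal propiolate, iodide). The coupling passes through the silyl iodoallenolate F1 and the silyl ether F2 and, after dilute HCl, should give tert-butyl (2Z)-2-[(1R)-1-hydroxybutyl]-3-iodoprop-2-enoate F3. Stille coupling of F3 with tributyl(1-ethoxyvinyl)stannane (Pd(PPh3)4, toluene, 80 °C) should give, with retention, the ethoxy diene F4. Work-up with 1 M HCl hydrolyses F4 to the hydroxy enone F5, and acetylation as in step 3 gives the acetoxy enone F6. Bromine is then placed on C4, the α-carbon of the C5 ketone, by the classical bromination–dehydrobromination of an enone: Br2 in CH2Cl2 gives the dibromide F7, and Et3N removes HBr (H from C4, Br from C3) to give 13. Any isomer with the acetyl group trans to the ester would be equilibrated by light, since only 13 can close in step 5.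

Step 7. The amine-induced elimination may give both C5=C6 geometries, or the base may attack C4 by addition–elimination or disturb the allylic acetate. The fallback sets out from 16 and comes back at target 19 without any amine. N-Iodosuccinimide in wet MeCN should add iodine to C6 and water to C5 to give the iodo lactol F9. Dehydration of F9 with P2O5 in CH2Cl2, as in step 6, then forms the C5=C6 bond under acid, where the geometry is under thermodynamic control and iodine should settle away from the C4 bromine.

Step 4. Ozone may also cleave the C3=C4 bond or over-oxidise the diene before the end-point is seen. The fallback sets out from 11 and comes back at 13 in two milder stages: OsO4 (cat.) and N-methylmorpholine N-oxide in acetone/water should dihydroxylate only the isopropenyl alkene to the diol F8, and NaIO4 in THF/water cleaves the glycol to 13.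

Further compounds
F1 | step 2 | [(1-tert-butoxy-3-iodopropa-1,2-dien-1-yl)oxy]trimethylsilane | IC=C=C(OC(C)(C)C)O[Si](C)(C)C
F2 | step 2 | tert-butyl (2Z)-3-iodo-2-[(1R)-1-(trimethylsilyloxy)butyl]prop-2-enoate | CCC[C@@H](O[Si](C)(C)C)/C(C(=O)OC(C)(C)C)=C/I
F3 | step 2 | tert-butyl (2Z)-2-[(1R)-1-hydroxybutyl]-3-iodoprop-2-enoate | CCC[C@@H](O)/C(C(=O)OC(C)(C)C)=C/I
F4 | step 2 | tert-butyl (2Z)-4-ethoxy-2-[(1R)-1-hydroxybutyl]penta-2,4-dienoate | CCC[C@@H](O)/C(C(=O)OC(C)(C)C)=C/C(OCC)=C
F5 | step 2 | tert-butyl (2Z)-2-[(1R)-1-hydroxybutyl]-4-oxopent-2-enoate | CCC[C@@H](O)/C(C(=O)OC(C)(C)C)=C/C(C)=O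
F6 | step 2 | tert-butyl (2Z)-2-[(1R)-1-acetoxybutyl]-4-oxopent-2-enoate | CCC[C@@H](OC(C)=O)/C(C(=O)OC(C)(C)C)=C/C(C)=O
F7 | step 2 | tert-butyl 2-[(1R)-1-acetoxybutyl]-2,3-dibromo-4-oxopentanoate (diastereomer mixture) | CCC[C@@H](OC(C)=O)C(Br)(C(=O)OC(C)(C)C)C(Br)C(C)=O
F8 | step 4 | tert-butyl (2E)-2-[(1R)-1-acetoxybutyl]-3-bromo-4,5-dihydroxy-4-methylpent-2-enoate (both C4 epimers) | CCC[C@@H](OC(C)=O)/C(C(=O)OC(C)(C)C)=C(\Br)C(C)(O)CO
F9 | step 7 | (1R)-1-[4-bromo-5-hydroxy-5-(iodomethyl)-2-oxo-2,5-dihydrofuran-3-yl]butyl acetate (both C5 epimers) | CCC[C@@H](OC(C)=O)C1=C(Br)C(O)(CI)OC1=O
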